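**Plan**

- Retrosynthesis: the allylic alcohol is cut back to the enoate, C7–OMe to C7–Si, and ring B is then cut across C3a–C7a, C4–C5 and C6–C7 (benzofuran numbering: O1; C2 carries syringyl ring A; C3 carries CH2OH; ring B is the benzo ring).
- Enabling feature: ring B consists of three two-carbon units (C3a–C4, C5–C6, C7–C7a), and the O1–C2–C3 bridge joins C7a to C3a. The bicycle therefore unravels to a 1,6-diyne (silyl ynol ether on O1, terminal alkyne on C3) plus methyl (E)-pent-2-en-4-ynoate.
- The diyne is cut at C2–C3 into MOM-protected syringaldehyde and an enantiopure propargylic mesylate.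
- Forward: C2–C3 is joined first (step 6), the ynol ether is installed (steps 7–8), the dihydrofuran ring and ring B close together (step 11), then C7 is oxygenated and the side chain reduced.
- Stereochemistry: C3 (S) comes from the (R)-mesylate (transfer hydrogenation, step 4) by chirality transfer; C2 (R) is set anti to it in the cyclic transition state of step 6. Neither centre is touched afterwards, and the (E)-alkene comes from the olefination in step 9.

Key step: step 11

Remark (assumption): in step 4 the alkynyl group is assumed to play the role it plays in alkynyl methyl ketones, with CH2OSi in the place of methyl; the descriptor is R only because CH2OSi outranks the alkyne.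

**Route**

Step 1
Reactants: 1 syringaldehyde
Product: 2 3,5-dimethoxy-4-(methoxymethoxy)benzaldehyde
Conditions: MOMCl, i-Pr2NEt, CH2Cl2, 0 °C to rt
Reagents that add atoms: chloromethyl methyl ether COCCl
Why: Williamson-type O-alkylation of the phenol gives an acetal ether that should withstand the organometallic, basic and fluoride steps that follow and leave only under acid.

Step 2
Reactants: 3 (tert-butyldimethylsilyloxy)acetaldehyde; 4 trimethylsilylacetylene
Product: 6 (±)-1-(tert-butyldimethylsilyloxy)-4-(trimethylsilyl)but-3-yn-2-ol, via lithium (trimethylsilyl)acetylide 5 (not isolated)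
Conditions: n-BuLi, THF, −78 °C; then 3, −78 to 0 °C; aq. NH4Cl
Reagents that add atoms: none
Why: 1,2-addition of a lithium acetylide to the aldehyde gives the propargylic alcohol, left racemic because the centre is erased in step 3.

Step 3
Reactants: 6 (±)-1-(tert-butyldimethylsilyloxy)-4-(trimethylsilyl)but-3-yn-2-ol
Product: 7 1-(tert-butyldimethylsilyloxy)-4-(trimethylsilyl)but-3-yn-2-one
Conditions: Dess–Martin periodinane, NaHCO3, CH2Cl2, 0 °C to rt
Reagents that add atoms: none
Why: Dess–Martin oxidation under buffered conditions should give the ynone without touching the silyl ether or the alkynylsilane.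

Step 4
Reactants: 7 1-(tert-butyldimethylsilyloxy)-4-(trimethylsilyl)but-3-yn-2-one
Product: 8 (R)-1-(tert-butyldimethylsilyloxy)-4-(trimethylsilyl)but-3-yn-2-ol
Conditions: RuCl[(S,S)-TsDPEN](p-cymene) (2 mol%), i-PrOH, rt
Reagents that add atoms: none
Why: Noyori asymmetric transfer hydrogenation of an alkynyl ketone, in which the (S,S)-diamine ruthenium hydride should differentiate the alkynyl from the CH2OSi substituent and deliver hydride to the face that gives the (R)-carbinol.

Step 5
Reactants: 8 (R)-1-(tert-butyldimethylsilyloxy)-4-(trimethylsilyl)but-3-yn-2-ol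
Product: 9 (R)-1-(tert-butyldimethylsilyloxy)-4-(trimethylsilyl)but-3-yn-2-yl methanesulfonate
Conditions: MsCl, Et3N, CH2Cl2, −78 to 0 °C
Reagents that add atoms: methanesulfonyl chloride CS(=O)(=O)Cl
Why: O-sulfonylation breaks no bond to the stereocentre and provides the leaving group for ionisation by zerovalent palladium.

Step 6
Reactants: 9 (R)-1-(tert-butyldimethylsilyloxy)-4-(trimethylsilyl)but-3-yn-2-yl methanesulfonate; 2 3,5-dimethoxy-4-(methoxymethoxy)benzaldehyde
Product: 11 (1R,2S)-2-[(tert-butyldimethylsilyloxy)methyl]-1-[3,5-dimethoxy-4-(methoxymethoxy)phenyl]-4-(trimethylsilyl)but-3-yn-1-ol, via allenylzinc reagent 10 (not isolated)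
Conditions: Pd(OAc)2 (5 mol%), PPh3 (5 mol%), Et2Zn (3 equiv), THF, −78 to −20 °C
Reagents that add atoms: none
Why: Marshall propargylation, in which zerovalent palladium displaces the mesylate anti (SN2'), transmetalation gives the axially chiral allenylzinc, and its addition through a cyclic SE2' transition state sets the CH2OSi-bearing carbon (S, net inversion at the former mesylate carbon) and the carbinol carbon (R, anti, the aryl group avoiding the CH2OSi substituent).

Step 7
Reactants: 11 (1R,2S)-2-[(tert-butyldimethylsilyloxy)methyl]-1-[3,5-dimethoxy-4-(methoxymethoxy)phenyl]-4-(trimethylsilyl)but-3-yn-1-ol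
Product: 15 benzyl({[(1R,2S)-2-[(tert-butyldimethylsilyloxy)methyl]-1-[3,5-dimethoxy-4-(methoxymethoxy)phenyl]-4-(trimethylsilyl)but-3-yn-1-yl]oxy}ethynyl)dimethylsilane, via potassium alkoxide 12 (not isolated), via dichlorovinyl ether 13 (not isolated), via lithium alkoxyacetylide 14 (not isolated)
Conditions: KH, THF, 0 °C; Cl2C=CHCl, −50 °C to rt; n-BuLi (2.5 equiv), −78 °C; BnMe2SiCl, −78 to 0 °C
Reagents that add atoms: trichloroethylene ClC=C(Cl)Cl; benzylchlorodimethylsilane C[Si](C)(Cl)Cc1ccccc1
Why: One-pot trichloroethylene route to alkynyl ethers, in which the alkoxide adds to dichloroacetylene formed in the flask, n-BuLi effects dehydrochlorination and chlorine–lithium exchange, and the lithium alkoxyacetylide is C-silylated, the benzylic C–O bond and both stereocentres staying intact.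

Step 8
Reactants: 15 benzyl({[(1R,2S)-2-[(tert-butyldimethylsilyloxy)methyl]-1-[3,5-dimethoxy-4-(methoxymethoxy)phenyl]-4-(trimethylsilyl)but-3-yn-1-yl]oxy}ethynyl)dimethylsilane
Product: 16 benzyl({[(1R,2S)-2-[(tert-butyldimethylsilyloxy)methyl]-1-[3,5-dimethoxy-4-(methoxymethoxy)phenyl]but-3-yn-1-yl]oxy}ethynyl)dimethylsilane
Conditions: K2CO3 (0.2 equiv), MeOH–THF, −20 °C, stopped when the C-silyl alkyne is consumed; Et3N-deactivated silica
Reagents that add atoms: none
Why: Base-catalysed protodesilylation of an alkynylsilane, run cold so that the least hindered trimethylsilyl group should leave before the larger benzyldimethylsilyl group, while the TBS ether and MOM acetal are inert to carbonate.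

Step 9
Reactants: 17 3-(trimethylsilyl)prop-2-ynal
Product: 18 methyl (E)-5-(trimethylsilyl)pent-2-en-4-ynoate
Conditions: (MeO)2P(O)CH2CO2Me, LiCl, i-Pr2NEt, MeCN, 0 °C to rt
Reagents that add atoms: trimethyl phosphonoacetate COC(=O)CP(=O)(OC)OC
Why: Horner–Wadsworth–Emmons olefination under Masamune–Roush conditions should give the (E)-enoate from the ynal.

Step 10
Reactants: 18 methyl (E)-5-(trimethylsilyl)pent-2-en-4-ynoate
Product: 19 methyl (E)-pent-2-en-4-ynoate
Conditions: K2CO3 (0.1 equiv), MeOH, 0 °C, short reaction time; used as a solution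
Reagents that add atoms: none
Why: Carbonate-catalysed protodesilylation of the alkynylsilane should be complete within minutes, faster than conjugate addition of methanol to the enynoate.

Step 11
Reactants: 16 benzyl({[(1R,2S)-2-[(tert-butyldimethylsilyloxy)methyl]-1-[3,5-dimethoxy-4-(methoxymethoxy)phenyl]but-3-yn-1-yl]oxy}ethynyl)dimethylsilane; 19 methyl (E)-pent-2-en-4-ynoate
Product: 20 methyl (E)-3-[(2R,3S)-7-(benzyldimethylsilyl)-3-[(tert-butyldimethylsilyloxy)methyl]-2-[3,5-dimethoxy-4-(methoxymethoxy)phenyl]-2,3-dihydro-1-benzofuran-5-yl]prop-2-enoate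
Conditions: Cp*RuCl(cod) (10 mol%), 19 (3 equiv), ClCH2CH2Cl, 20 °C, slow addition of 16
Reagents that add atoms: none
Why: Oxidative coupling of the silyl ynol ether and the terminal alkyne of 16 at the Cp*RuCl fragment gives a bicyclic ruthenacyclopentadiene (C3a–C7a bond), the alkyne of 19 inserts, and reductive elimination forms C4–C5 and C6–C7 and releases the arene. The closest known reactions are the Cp*RuCl(cod)-catalysed (2+2+2) cycloaddition of 1,6-diynes with terminal alkynes and the rhodium-catalysed cyclotrimerisations of ynamide-tethered diynes to indolines and of aryl alkynyl ether diynes to dibenzofurans, so the alkyl silyl ynol ether is a new member of a known substrate class. The dihydrofuran ring closes in the oxidative cyclisation as the five-membered ring spanned by the O1–C2–C3 tether, and ring B closes in the insertion and reductive elimination as a six-membered carbocycle built from three alkynes. No stereocentre is created: C2 and C3 were set in step 6, no bond to either is made or broken, and their trans relationship is carried into the ring. The ester-bearing alkyne carbon must bond to C4 and the CH terminus to C7, which the bulky BnMe2Si group on the C7 end of the ruthenacycle should enforce (meta orientation), and cross-coupling must beat self-coupling of the diyne, which slow addition of 16 to excess 19 should secure. Room temperature is needed because the benzylic ynol ether would otherwise lose silylketene by a retro-ene path or rearrange sigmatropically.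

Step 12
Reactants: 20 methyl (E)-3-[(2R,3S)-7-(benzyldimethylsilyl)-3-[(tert-butyldimethylsilyloxy)methyl]-2-[3,5-dimethoxy-4-(methoxymethoxy)phenyl]-2,3-dihydro-1-benzofuran-5-yl]prop-2-enoate
Product: 22 methyl (E)-3-[(2R,3S)-7-hydroxy-3-(hydroxymethyl)-2-[3,5-dimethoxy-4-(methoxymethoxy)phenyl]-2,3-dihydro-1-benzofuran-5-yl]prop-2-enoate, via arylsilanol 21 (not isolated)
Conditions: Bu4NF (3 equiv), THF, 0 °C to rt; then KHCO3, 30% H2O2, MeOH, rt
Reagents that add atoms: hydrogen peroxide OO
Why: Tamao–Fleming oxidation, in which fluoride cleaves the benzyl–silicon bond and the TBS ether and hydroperoxide then moves the aryl group from silicon to oxygen at C7, the enoate being a poor acceptor for hydroperoxide.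

Step 13
Reactants: 22 methyl (E)-3-[(2R,3S)-7-hydroxy-3-(hydroxymethyl)-2-[3,5-dimethoxy-4-(methoxymethoxy)phenyl]-2,3-dihydro-1-benzofuran-5-yl]prop-2-enoate
Product: 23 methyl (E)-3-[(2R,3S)-3-(hydroxymethyl)-7-methoxy-2-[3,5-dimethoxy-4-(methoxymethoxy)phenyl]-2,3-dihydro-1-benzofuran-5-yl]prop-2-enoate
Conditions: MeI, K2CO3, acetone, rt
Reagents that add atoms: iodomethane CI
Why: Williamson methylation of the only free phenol (ring A is still masked as its MOM ether) should leave the primary alcohol untouched under carbonate.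

Step 14
Reactants: 23 methyl (E)-3-[(2R,3S)-3-(hydroxymethyl)-7-methoxy-2-[3,5-dimethoxy-4-(methoxymethoxy)phenyl]-2,3-dihydro-1-benzofuran-5-yl]prop-2-enoate
Product: 24 methyl (E)-3-[(2R,3S)-2-(4-hydroxy-3,5-dimethoxyphenyl)-3-(hydroxymethyl)-7-methoxy-2,3-dihydro-1-benzofuran-5-yl]prop-2-enoate
Conditions: HCl (2 M in MeOH), MeOH–THF, rt
Reagents that add atoms: none
Why: Acid-catalysed acetal exchange removes the aryl MOM ether while the side chain is still an acid-stable enoate and not an ionisable cinnamyl alcohol, and the trans dihydrofuran is the thermodynamic isomer should the benzylic C–O bond ionise reversibly.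

Step 15
Reactants: 24 methyl (E)-3-[(2R,3S)-2-(4-hydroxy-3,5-dimethoxyphenyl)-3-(hydroxymethyl)-7-methoxy-2,3-dihydro-1-benzofuran-5-yl]prop-2-enoate
Product: 25 (E)-3-[(2R,3S)-2-(4-hydroxy-3,5-dimethoxyphenyl)-3-(hydroxymethyl)-7-methoxy-2,3-dihydro-1-benzofuran-5-yl]prop-2-en-1-ol
Conditions: i-Bu2AlH (5 equiv), CH2Cl2, −78 to −40 °C; aq. potassium sodium tartrate (KNaC4H4O6)
Reagents that add atoms: none
Why: 1,2-reduction of the α,β-unsaturated ester by excess i-Bu2AlH at low temperature should give the (E)-allylic alcohol without touching the alkene, the phenol and alcohol being carried as aluminium alkoxides.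

**Compound list**

1 | syringaldehyde | COc1cc(C=O)cc(OC)c1O | starting material
2 | 3,5-dimethoxy-4-(methoxymethoxy)benzaldehyde | COCOc1c(OC)cc(C=O)cc1OC | intermediate
3 | (tert-butyldimethylsilyloxy)acetaldehyde | O=CCO[Si](C)(C)C(C)(C)C | starting material
4 | trimethylsilylacetylene | C#C[Si](C)(C)C | starting material
5 | lithium (trimethylsilyl)acetylide | [Li]C#C[Si](C)(C)C | intermediate
6 | (±)-1-(tert-butyldimethylsilyloxy)-4-(trimethylsilyl)but-3-yn-2-ol | OC(CO[Si](C)(C)C(C)(C)C)C#C[Si](C)(C)C | intermediate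
7 | 1-(tert-butyldimethylsilyloxy)-4-(trimethylsilyl)but-3-yn-2-one | O=C(CO[Si](C)(C)C(C)(C)C)C#C[Si](C)(C)C | intermediate
8 | (R)-1-(tert-butyldimethylsilyloxy)-4-(trimethylsilyl)but-3-yn-2-ol | O[C@@H](CO[Si](C)(C)C(C)(C)C)C#C[Si](C)(C)C | intermediate
9 | (R)-1-(tert-butyldimethylsilyloxy)-4-(trimethylsilyl)but-3-yn-2-yl methanesulfonate | CS(=O)(=O)O[C@@H](CO[Si](C)(C)C(C)(C)C)C#C[Si](C)(C)C | intermediate
10 | ethyl[(aR)-4-(tert-butyldimethylsilyloxy)-1-(trimethylsilyl)buta-1,2-dien-1-yl]zinc (axial configuration given in the name; SMILES without axial tag) | CC[Zn]C(=C=CCO[Si](C)(C)C(C)(C)C)[Si](C)(C)C | intermediate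
11 | (1R,2S)-2-[(tert-butyldimethylsilyloxy)methyl]-1-[3,5-dimethoxy-4-(methoxymethoxy)phenyl]-4-(trimethylsilyl)but-3-yn-1-ol (anti) | COCOc1c(OC)cc(cc1OC)[C@H](O)[C@H](CO[Si](C)(C)C(C)(C)C)C#C[Si](C)(C)C | intermediate
12 | potassium alkoxide of 11 | COCOc1c(OC)cc(cc1OC)[C@H]([O-])[C@H](CO[Si](C)(C)C(C)(C)C)C#C[Si](C)(C)C.[K+] | intermediate
13 | (E)-1,2-dichlorovinyl ether of 11 | COCOc1c(OC)cc(cc1OC)[C@H](O/C(Cl)=C\Cl)[C@H](CO[Si](C)(C)C(C)(C)C)C#C[Si](C)(C)C | intermediate
14 | lithium alkoxyacetylide (lithioethynyl ether of 11) | COCOc1c(OC)cc(cc1OC)[C@H](OC#C[Li])[C@H](CO[Si](C)(C)C(C)(C)C)C#C[Si](C)(C)C | intermediate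
15 | benzyl({[(1R,2S)-2-[(tert-butyldimethylsilyloxy)methyl]-1-[3,5-dimethoxy-4-(methoxymethoxy)phenyl]-4-(trimethylsilyl)but-3-yn-1-yl]oxy}ethynyl)dimethylsilane | COCOc1c(OC)cc(cc1OC)[C@H](OC#C[Si](C)(C)Cc2ccccc2)[C@H](CO[Si](C)(C)C(C)(C)C)C#C[Si](C)(C)C | intermediate
16 | benzyl({[(1R,2S)-2-[(tert-butyldimethylsilyloxy)methyl]-1-[3,5-dimethoxy-4-(methoxymethoxy)phenyl]but-3-yn-1-yl]oxy}ethynyl)dimethylsilane | COCOc1c(OC)cc(cc1OC)[C@H](OC#C[Si](C)(C)Cc2ccccc2)[C@H](CO[Si](C)(C)C(C)(C)C)C#C | intermediate
17 | 3-(trimethylsilyl)prop-2-ynal | C[Si](C)(C)C#CC=O | starting material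
18 | methyl (E)-5-(trimethylsilyl)pent-2-en-4-ynoate | COC(=O)/C=C/C#C[Si](C)(C)C | intermediate
19 | methyl (E)-pent-2-en-4-ynoate | COC(=O)/C=C/C#C | intermediate
20 | methyl (E)-3-[(2R,3S)-7-(benzyldimethylsilyl)-3-[(tert-butyldimethylsilyloxy)methyl]-2-[3,5-dimethoxy-4-(methoxymethoxy)phenyl]-2,3-dihydro-1-benzofuran-5-yl]prop-2-enoate (trans) | COCOc1c(OC)cc(cc1OC)[C@@H]1Oc2c([Si](C)(C)Cc3ccccc3)cc(/C=C/C(=O)OC)cc2[C@H]1CO[Si](C)(C)C(C)(C)C | intermediate
21 | methyl (E)-3-[(2R,3S)-7-(hydroxydimethylsilyl)-3-(hydroxymethyl)-2-[3,5-dimethoxy-4-(methoxymethoxy)phenyl]-2,3-dihydro-1-benzofuran-5-yl]prop-2-enoate | COCOc1c(OC)cc(cc1OC)[C@@H]1Oc2c([Si](C)(C)O)cc(/C=C/C(=O)OC)cc2[C@H]1CO | intermediate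
22 | methyl (E)-3-[(2R,3S)-7-hydroxy-3-(hydroxymethyl)-2-[3,5-dimethoxy-4-(methoxymethoxy)phenyl]-2,3-dihydro-1-benzofuran-5-yl]prop-2-enoate | COCOc1c(OC)cc(cc1OC)[C@@H]1Oc2c(O)cc(/C=C/C(=O)OC)cc2[C@H]1CO | intermediate
23 | methyl (E)-3-[(2R,3S)-3-(hydroxymethyl)-7-methoxy-2-[3,5-dimethoxy-4-(methoxymethoxy)phenyl]-2,3-dihydro-1-benzofuran-5-yl]prop-2-enoate | COCOc1c(OC)cc(cc1OC)[C@@H]1Oc2c(OC)cc(/C=C/C(=O)OC)cc2[C@H]1CO | intermediate
24 | methyl (E)-3-[(2R,3S)-2-(4-hydroxy-3,5-dimethoxyphenyl)-3-(hydroxymethyl)-7-methoxy-2,3-dihydro-1-benzofuran-5-yl]prop-2-enoate | COc1cc(cc(OC)c1O)[C@@H]1Oc2c(OC)cc(/C=C/C(=O)OC)cc2[C@H]1CO | intermediate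
25 | (E)-3-[(2R,3S)-2-(4-hydroxy-3,5-dimethoxyphenyl)-3-(hydroxymethyl)-7-methoxy-2,3-dihydro-1-benzofuran-5-yl]prop-2-en-1-ol | COc1cc([C@@H]2Oc3c(OC)cc(/C=C/CO)cc3[C@H]2CO)cc(OC)c1O | target

**Step count and risks**

Total step count: 15. Longest linear sequence: 12 steps (steps 2–8 and 11–15, from 3 and 4).

Steps most likely to fail:

1. Step 11. The hindered, silyl-substituted ruthenacycle may capture the conjugated enynoate too slowly. Self-coupling of the diyne through its own terminal alkyne and thermal decay of the benzylic ynol ether would then outrun the cross-cycloaddition. The fallback sets out from 16 and uses methyl propiolate in large excess as a smaller, more activated partner under the same ruthenium catalysis. This should give methyl (2R,3S)-7-(benzyldimethylsilyl)-3-[(tert-butyldimethylsilyloxy)methyl]-2-[3,5-dimethoxy-4-(methoxymethoxy)phenyl]-2,3-dihydro-1-benzofuran-5-carboxylate F1. Reduction with i-Bu2AlH should give the benzylic alcohol [(2R,3S)-7-(benzyldimethylsilyl)-3-[(tert-butyldimethylsilyloxy)methyl]-2-[3,5-dimethoxy-4-(methoxymethoxy)phenyl]-2,3-dihydro-1-benzofuran-5-yl]methanol F2. Oxidation with MnO2 should give the corresponding 5-carbaldehyde F3. Horner–Wadsworth–Emmons olefination with trimethyl phosphonoacetate (LiCl, i-Pr2NEt) then returns to 20. The propenoate chain is thus built on the finished ring B instead of being carried in on the alkyne.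

2. Step 8. The benzyldimethylsilyl group may be lost from the ynol ether terminus as fast as, or faster than, the trimethylsilyl group. An alkoxyacetylide is likely a better leaving group from silicon than an alkylacetylide, and the size difference between the two silyl groups is small. The fallback sets out from 15 and lets the carbonate methanolysis run to completion, cleaving both alkynyl silanes to give {(1R,2S)-2-[(tert-butyldimethylsilyloxy)methyl]-1-[3,5-dimethoxy-4-(methoxymethoxy)phenyl]but-3-yn-1-yl} ethynyl ether F4. The same acidity difference is then used constructively: LiN(SiMe3)2 (1.0 equiv, THF, −78 °C) should deprotonate the alkoxyethyne C–H preferentially, and BnMe2SiCl should silylate that terminus only, returning to 16. Differentiation is by selective deprotonation instead of selective desilylation.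

3. Step 6. The silyloxy group may undergo β-elimination from the propargylzinc tautomer of the reagent, and the anti preference may erode with the electron-rich aromatic aldehyde. The fallback sets out from alcohol 8, which methyl chloroformate and pyridine should convert into methyl (R)-1-(tert-butyldimethylsilyloxy)-4-(trimethylsilyl)but-3-yn-2-yl carbonate F5. Copper-catalysed borylative substitution (CuCl, NaOt-Bu, Xantphos, B2pin2, THF) should proceed anti SN2' to give 2-[(aS)-4-(tert-butyldimethylsilyloxy)-1-(trimethylsilyl)buta-1,2-dien-1-yl]-4,4,5,5-tetramethyl-1,3,2-dioxaborolane F6. Warming this isolable, non-basic allenylboronate with aldehyde 2 in toluene should give, through a closed six-membered transition state and after aqueous work-up, the anti adduct 11. The sense of chirality transfer is the same as in step 6.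

**Further compounds**

F1 | step 11 | methyl (2R,3S)-7-(benzyldimethylsilyl)-3-[(tert-butyldimethylsilyloxy)methyl]-2-[3,5-dimethoxy-4-(methoxymethoxy)phenyl]-2,3-dihydro-1-benzofuran-5-carboxylate | COCOc1c(OC)cc(cc1OC)[C@@H]1Oc2c([Si](C)(C)Cc3ccccc3)cc(C(=O)OC)cc2[C@H]1CO[Si](C)(C)C(C)(C)C
F2 | step 11 | [(2R,3S)-7-(benzyldimethylsilyl)-3-[(tert-butyldimethylsilyloxy)methyl]-2-[3,5-dimethoxy-4-(methoxymethoxy)phenyl]-2,3-dihydro-1-benzofuran-5-yl]methanol | COCOc1c(OC)cc(cc1OC)[C@@H]1Oc2c([Si](C)(C)Cc3ccccc3)cc(CO)cc2[C@H]1CO[Si](C)(C)C(C)(C)C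
F3 | step 11 | (2R,3S)-7-(benzyldimethylsilyl)-3-[(tert-butyldimethylsilyloxy)methyl]-2-[3,5-dimethoxy-4-(methoxymethoxy)phenyl]-2,3-dihydro-1-benzofuran-5-carbaldehyde | COCOc1c(OC)cc(cc1OC)[C@@H]1Oc2c([Si](C)(C)Cc3ccccc3)cc(C=O)cc2[C@H]1CO[Si](C)(C)C(C)(C)C
F4 | step 8 | {(1R,2S)-2-[(tert-butyldimethylsilyloxy)methyl]-1-[3,5-dimethoxy-4-(methoxymethoxy)phenyl]but-3-yn-1-yl} ethynyl ether | COCOc1c(OC)cc(cc1OC)[C@H](OC#C)[C@H](CO[Si](C)(C)C(C)(C)C)C#C
F5 | step 6 | methyl (R)-1-(tert-butyldimethylsilyloxy)-4-(trimethylsilyl)but-3-yn-2-yl carbonate | COC(=O)O[C@@H](CO[Si](C)(C)C(C)(C)C)C#C[Si](C)(C)C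
F6 | step 6 | 2-[(aS)-4-(tert-butyldimethylsilyloxy)-1-(trimethylsilyl)buta-1,2-dien-1-yl]-4,4,5,5-tetramethyl-1,3,2-dioxaborolane (axial configuration given in the name; SMILES without axial tag) | CC1(C)OB(OC1(C)C)C(=C=CCO[Si](C)(C)C(C)(C)C)[Si](C)(C)C
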